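**Strategy.** With the carbocycle numbered so that the Z alkenes are C10=C1 and C4=C5 (methyls on C10 and C4, hydroxyl on C6, isopropyl on C7, 4-hydroxybenzoate on C8), the route rests on cutting C9–C10. The feature used is that C9 is the only sp3 carbon between the oxygenated C8 and the alkene carbon C10. It is set free as a radical from a carboxylic acid and joined at nickel to a Z vinyl iodide, which closes the ten-membered ring in one cathodic operation without touching C6–C8. The precursor is an open-chain (Z,Z)-iodo diene N-hydroxyphthalimide ester whose anti O6/O8 pair is locked as an acetonide; the aryl ester follows by Evans–Tishchenko reduction.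

Key step: step 13

**Remarks on the chemistry**
- Design correction: relative to C4=C5 the C9 radical is a hex-5-enyl radical (C9–C8–C7–C6–C5=C4). With separate groups on O6 and O8 it could close 5-exo onto C5, a clock reaction normally faster than a ten-membered closure. An O8 acyl group would also sit β to the radical and to the alkylnickel centre, and would make the active ester prone to base-induced elimination. The precursor therefore holds O6 and O8 in one 1,3-dioxane; because the 6,8-diol is anti, C5 and C9 are trans on that ring and cannot bond. The aryl ester is put on after ring closure.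
- Assumption: neryl acetate, (4S)-4-benzyl-1,3-thiazolidine-2-thione and 4-[(tert-butyldimethylsilyl)oxy]benzaldehyde are bought.
- The configuration at C7 is fixed in step 7 and never changes; only its CIP letter changes with the groups on C6/C8. C6 is set in step 7, directs C8 (step 9) and fixes the trans-dioxane, is removed in step 15 and is set again from C8 in step 16.

**Route**

Step 1
Reactants: 1 neryl acetate, (2Z)-3,7-dimethylocta-2,6-dien-1-yl acetate
Product: 2 (2Z)-5-(3,3-dimethyloxiran-2-yl)-3-methylpent-2-en-1-yl acetate (racemic at the oxirane carbon)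
Conditions: mCPBA, CH2Cl2, −20 to 0 °C
Reagents that add atoms: mCPBA (3-chloroperoxybenzoic acid), OOC(=O)c1cccc(Cl)c1
Why: Prilezhaev epoxidation should pick the electron-rich remote trisubstituted alkene because the C2=C3 alkene is deactivated by the allylic acetate; the racemic oxirane centre is destroyed in step 2.

Step 2
Reactants: 2 (2Z)-5-(3,3-dimethyloxiran-2-yl)-3-methylpent-2-en-1-yl acetate
Product: 3 (2Z)-3-methyl-6-oxohex-2-en-1-yl acetate
Conditions: H5IO6, THF/H2O, 0 °C
Reagents that add atoms: none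
Why: Periodic acid opens the epoxide to the glycol and cleaves it (Malaprade-type glycol cleavage) to the aldehyde and acetone without touching the Z allylic acetate.

Step 3
Reactants: 3 (2Z)-3-methyl-6-oxohex-2-en-1-yl acetate
Product: 4 (2Z,6Z)-7-iodo-3-methylocta-2,6-dien-1-yl acetate
Conditions: EtPPh3I, n-BuLi, THF, 0 °C; I2, −78 °C; NaN(SiMe3)2, −78 to −20 °C; then 3, −78 °C to rt
Reagents that add atoms: ethyltriphenylphosphonium iodide, CC[P+](c1ccccc1)(c1ccccc1)c1ccccc1.[I-]; iodine, II
Why: Stork–Zhao-type Wittig olefination with the non-stabilised α-iodo ylide should give the trisubstituted vinyl iodide with iodine cis to the chain (Z) through the kinetically favoured cis-oxaphosphetane.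

Step 4
Reactants: 4 (2Z,6Z)-7-iodo-3-methylocta-2,6-dien-1-yl acetate
Product: 5 (2Z,6Z)-7-iodo-3-methylocta-2,6-dien-1-ol
Conditions: K2CO3 (cat.), MeOH, 0 °C to rt
Reagents that add atoms: none
Why: Base-catalysed transesterification with methanol removes the acetate and puts neither alkene geometry at risk.

Step 5
Reactants: 5 (2Z,6Z)-7-iodo-3-methylocta-2,6-dien-1-ol
Product: 6 (2Z,6Z)-7-iodo-3-methylocta-2,6-dienal
Conditions: Dess–Martin periodinane, pyridine, CH2Cl2, 0 °C
Reagents that add atoms: none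
Why: Buffered Dess–Martin oxidation of the allylic alcohol should give the Z enal without Z-to-E isomerisation; the aldehyde is used at once.

Step 6
Reactants: 7 (4S)-4-benzyl-1,3-thiazolidine-2-thione; 8 isovaleryl chloride (3-methylbutanoyl chloride)
Product: 9 (4S)-4-benzyl-3-(3-methylbutanoyl)-1,3-thiazolidine-2-thione
Conditions: Et3N, DMAP (cat.), CH2Cl2, 0 °C to rt
Reagents that add atoms: none
Why: N-acylation of the thiazolidinethione by the acid chloride (Schotten–Baumann-type amide formation) leaves the auxiliary stereocentre untouched.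

Step 7
Reactants: 9 (4S)-4-benzyl-3-(3-methylbutanoyl)-1,3-thiazolidine-2-thione; 6 (2Z,6Z)-7-iodo-3-methylocta-2,6-dienal
Product: 11 (4S)-4-benzyl-3-[(2S,3R,4Z,8Z)-3-hydroxy-9-iodo-5-methyl-2-(propan-2-yl)deca-4,8-dienoyl]-1,3-thiazolidine-2-thione, via chlorotitanium Z-enolate 10 (not isolated)
Conditions: TiCl4 (1.05 equiv), i-Pr2NEt (1.1 equiv), N-methyl-2-pyrrolidinone (1 equiv), CH2Cl2, 0 °C; then 6, −78 to 0 °C
Reagents that add atoms: none
Why: Crimmins titanium aldol in its Evans-syn mode: the Z-enolate reacts through a non-chelated Zimmerman–Traxler chair on the face away from the benzyl group, which sets ring C7 and C6 (2S,3R in the acyl chain) syn.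

Step 8
Reactants: 11 (4S)-4-benzyl-3-[(2S,3R,4Z,8Z)-3-hydroxy-9-iodo-5-methyl-2-(propan-2-yl)deca-4,8-dienoyl]-1,3-thiazolidine-2-thione
Product: 13 methyl (4S,5R,6Z,10Z)-5-hydroxy-11-iodo-7-methyl-3-oxo-4-(propan-2-yl)dodeca-6,10-dienoate, via acylmalonic half ester 12 (not isolated)
Conditions: KO2CCH2CO2Me, MgCl2, imidazole, THF, rt; dilute HCl work-up
Reagents that add atoms: potassium methyl malonate, COC(=O)CC(=O)[O-].[K+]
Why: Masamune–Brooks-type C-acylation of the magnesium malonate by the activated thiazolidinethione amide, then decarboxylation, should give the β-keto ester (ring C8 ketone, C9 methylene) under near-neutral conditions that tolerate the free hydroxyl and do not epimerise C7.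

Step 9
Reactants: 13 methyl (4S,5R,6Z,10Z)-5-hydroxy-11-iodo-7-methyl-3-oxo-4-(propan-2-yl)dodeca-6,10-dienoate
Product: 15 methyl (3R,4R,5R,6Z,10Z)-3,5-dihydroxy-11-iodo-7-methyl-4-(propan-2-yl)dodeca-6,10-dienoate, via C6 alkoxydiacetoxyborohydride 14 (not isolated)
Conditions: Me4NBH(OAc)3, MeCN/AcOH (1:1), −30 °C
Reagents that add atoms: none
Why: Evans–Saksena directed reduction: ligand exchange at the ring C6 hydroxyl and internal hydride delivery through a chair transition state should set ring C8 (R) anti to C6.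

Step 10
Reactants: 15 methyl (3R,4R,5R,6Z,10Z)-3,5-dihydroxy-11-iodo-7-methyl-4-(propan-2-yl)dodeca-6,10-dienoate
Product: 16 methyl 2-[(4R,5R,6R)-6-[(1Z,5Z)-6-iodo-2-methylhepta-1,5-dien-1-yl]-2,2-dimethyl-5-(propan-2-yl)-1,3-dioxan-4-yl]acetate
Conditions: 2,2-dimethoxypropane, PPTS (cat.), CH2Cl2, rt
Reagents that add atoms: 2,2-dimethoxypropane, COC(C)(C)OC
Why: Acid-catalysed transketalisation (acetonide formation) should lock the anti 6,8-diol in a 1,3-dioxane faster than the δ-hydroxy ester can lactonise.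

Step 11
Reactants: 16 methyl 2-[(4R,5R,6R)-6-[(1Z,5Z)-6-iodo-2-methylhepta-1,5-dien-1-yl]-2,2-dimethyl-5-(propan-2-yl)-1,3-dioxan-4-yl]acetate
Product: 17 2-[(4R,5R,6R)-6-[(1Z,5Z)-6-iodo-2-methylhepta-1,5-dien-1-yl]-2,2-dimethyl-5-(propan-2-yl)-1,3-dioxan-4-yl]acetic acid
Conditions: LiOH, THF/MeOH/H2O, 0 °C to rt; then dilute HCl to pH 4, 0 °C
Reagents that add atoms: lithium hydroxide, [Li+].[OH-]
Why: Saponification of the methyl ester; the acetal, the vinyl iodide and the β-alkoxy centre are stable to cold LiOH.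

Step 12
Reactants: 17 2-[(4R,5R,6R)-6-[(1Z,5Z)-6-iodo-2-methylhepta-1,5-dien-1-yl]-2,2-dimethyl-5-(propan-2-yl)-1,3-dioxan-4-yl]acetic acid
Product: 18 1,3-dioxo-1,3-dihydro-2H-isoindol-2-yl 2-[(4R,5R,6R)-6-[(1Z,5Z)-6-iodo-2-methylhepta-1,5-dien-1-yl]-2,2-dimethyl-5-(propan-2-yl)-1,3-dioxan-4-yl]acetate
Conditions: N-hydroxyphthalimide, N,N′-diisopropylcarbodiimide, DMAP (cat.), CH2Cl2, rt
Reagents that add atoms: N-hydroxyphthalimide, ON1C(=O)c2ccccc2C1=O
Why: Steglich-type carbodiimide esterification gives the redox-active ester; the β-oxygen is an acetal oxygen, so base-induced elimination of the active ester is not expected.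

Step 13
Reactants: 18 1,3-dioxo-1,3-dihydro-2H-isoindol-2-yl 2-[(4R,5R,6R)-6-[(1Z,5Z)-6-iodo-2-methylhepta-1,5-dien-1-yl]-2,2-dimethyl-5-(propan-2-yl)-1,3-dioxan-4-yl]acetate
Product: 19 (1R,2Z,6Z,9R,13R)-3,7,11,11-tetramethyl-13-(propan-2-yl)-10,12-dioxabicyclo[7.3.1]trideca-2,6-diene (the O6/O8 acetonide of the ten-membered dienediol)
Conditions: NiBr2(dme) (0.3 equiv), 2,2′-bipyridine (0.36 equiv), LiBr, DMF, Zn anode, reticulated vitreous carbon cathode, undivided cell, constant current, rt; 18 added by syringe pump (about 2 mM final)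
Reagents that add atoms: none
Why: Proposed new method: cathodic reduction of divalent nickel–bipyridine gives low-valent nickel that inserts into the C10–I bond with retention of the Z geometry, while single-electron reduction of the phthalimide ester (by univalent nickel or at the cathode) expels CO2 and leaves the primary C9 radical; the alkenylnickel captures this radical and reductive elimination from trivalent nickel forms C9–C10. The closest known reaction type is the nickel-electrocatalysed decarboxylative alkenylation of redox-active esters with alkenyl halides, known only between two molecules. The ten-membered carbocycle closes end to end by sp3–sp2 reductive elimination at nickel (through an eleven-membered nickelacycle), not by radical addition to an alkene. No stereocentre is formed: C6, C7 and C8 are spectators and the C10=C1 geometry follows from stereoretentive oxidative addition. The step needs coupling at nickel to beat 5-exo attack of C9 on C5, reduction or dimerisation of the radical and loss of the β-oxygen; the trans-dioxane (C5 on C6 and C9 on C8 on opposite faces) makes the 5-exo product an unattainable trans-bridged bicyclo[3.2.1]octane, the β-oxygen is a poor acetal leaving group, the two Z alkenes pre-bend the chain, and slow addition under current control keeps the radical concentration low.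

Step 14
Reactants: 19 (1R,2Z,6Z,9R,13R)-3,7,11,11-tetramethyl-13-(propan-2-yl)-10,12-dioxabicyclo[7.3.1]trideca-2,6-diene
Product: 20 (1R,2R,3R,4Z,8Z)-5,9-dimethyl-2-(propan-2-yl)cyclodeca-4,8-diene-1,3-diol
Conditions: PPTS, MeOH, rt
Reagents that add atoms: none
Why: Acid-catalysed transketalisation to methanol; the strained anti-acetonide should exchange under conditions too mild to ionise the allylic C6–O bond or protonate the ring alkenes.

Step 15
Reactants: 20 (1R,2R,3R,4Z,8Z)-5,9-dimethyl-2-(propan-2-yl)cyclodeca-4,8-diene-1,3-diol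
Product: 21 (2Z,6Z,9R,10R)-9-hydroxy-3,7-dimethyl-10-(propan-2-yl)cyclodeca-2,6-dien-1-one
Conditions: MnO2 (activated, excess), CH2Cl2, rt
Reagents that add atoms: none
Why: MnO2 oxidises allylic alcohols selectively, so only the ring C6 hydroxyl becomes the enone and the C8 hydroxyl is left as the only alcohol; the C6 centre is removed on purpose and set again in step 16.

Step 16
Reactants: 21 (2Z,6Z,9R,10R)-9-hydroxy-3,7-dimethyl-10-(propan-2-yl)cyclodeca-2,6-dien-1-one; 22 4-[(tert-butyldimethylsilyl)oxy]benzaldehyde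
Product: 24 (1R,3Z,7Z,9R,10S)-9-hydroxy-3,7-dimethyl-10-(propan-2-yl)cyclodeca-3,7-dien-1-yl 4-[(tert-butyldimethylsilyl)oxy]benzoate, via C8 hemiacetal 23 (not isolated)
Conditions: 22 (5 equiv), SmI2 (0.3 equiv), THF, −10 °C
Reagents that add atoms: none
Why: Evans–Tishchenko reduction: the C8 hydroxyl forms a samarium-bound hemiacetal with the aldehyde and its hydride passes to the C6 ketone through a chair-like bicyclic transition state, so the aroyl group must end on O8 and C6 (R) is set anti to C8.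

Step 17
Reactants: 24 (1R,3Z,7Z,9R,10S)-9-hydroxy-3,7-dimethyl-10-(propan-2-yl)cyclodeca-3,7-dien-1-yl 4-[(tert-butyldimethylsilyl)oxy]benzoate
Product: 25 (1R,3Z,7Z,9R,10S)-9-hydroxy-3,7-dimethyl-10-(propan-2-yl)cyclodeca-3,7-dien-1-yl 4-hydroxybenzoate (target)
Conditions: KHF2, MeOH, rt
Reagents that add atoms: none
Why: Bifluoride desilylation is selective for the aryl silyl ether and is slightly acidic, so O8-to-O6 acyl migration is not expected.

**Compound list**

1 | neryl acetate, (2Z)-3,7-dimethylocta-2,6-dien-1-yl acetate | CC(C)=CCC/C(C)=C\COC(C)=O | starting material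
2 | (2Z)-5-(3,3-dimethyloxiran-2-yl)-3-methylpent-2-en-1-yl acetate (racemic oxirane) | CC1(C)OC1CC/C(C)=C\COC(C)=O | intermediate
3 | (2Z)-3-methyl-6-oxohex-2-en-1-yl acetate | O=CCC/C(C)=C\COC(C)=O | intermediate
4 | (2Z,6Z)-7-iodo-3-methylocta-2,6-dien-1-yl acetate | I/C(C)=C\CC/C(C)=C\COC(C)=O | intermediate
5 | (2Z,6Z)-7-iodo-3-methylocta-2,6-dien-1-ol | I/C(C)=C\CC/C(C)=C\CO | intermediate
6 | (2Z,6Z)-7-iodo-3-methylocta-2,6-dienal | I/C(C)=C\CC/C(C)=C\C=O | intermediate
7 | (4S)-4-benzyl-1,3-thiazolidine-2-thione | S=C1N[C@@H](Cc2ccccc2)CS1 | starting material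
8 | isovaleryl chloride (3-methylbutanoyl chloride) | CC(C)CC(Cl)=O | starting material
9 | (4S)-4-benzyl-3-(3-methylbutanoyl)-1,3-thiazolidine-2-thione | CC(C)CC(=O)N1[C@@H](Cc2ccccc2)CSC1=S | intermediate
10 | trichlorotitanium (Z)-enolate of 9 | CC(C)/C=C(\O[Ti](Cl)(Cl)Cl)N1[C@@H](Cc2ccccc2)CSC1=S | intermediate (not isolated)
11 | (4S)-4-benzyl-3-[(2S,3R,4Z,8Z)-3-hydroxy-9-iodo-5-methyl-2-(propan-2-yl)deca-4,8-dienoyl]-1,3-thiazolidine-2-thione | I/C(C)=C\CC/C(C)=C\[C@@H](O)[C@H](C(C)C)C(=O)N1[C@@H](Cc2ccccc2)CSC1=S | intermediate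
12 | 2-[(2S,3R,4Z,8Z)-3-hydroxy-9-iodo-5-methyl-2-(propan-2-yl)deca-4,8-dienoyl]-3-methoxy-3-oxopropanoic acid (malonate carbon unassigned) | I/C(C)=C\CC/C(C)=C\[C@@H](O)[C@H](C(C)C)C(=O)C(C(=O)O)C(=O)OC | intermediate (not isolated)
13 | methyl (4S,5R,6Z,10Z)-5-hydroxy-11-iodo-7-methyl-3-oxo-4-(propan-2-yl)dodeca-6,10-dienoate | I/C(C)=C\CC/C(C)=C\[C@@H](O)[C@H](C(C)C)C(=O)CC(=O)OC | intermediate
14 | tetramethylammonium diacetoxy(alkoxy)hydroborate formed at the C5 hydroxyl of 13 (ring C6) | I/C(C)=C\CC/C(C)=C\[C@@H](O[BH-](OC(C)=O)OC(C)=O)[C@H](C(C)C)C(=O)CC(=O)OC.C[N+](C)(C)C | intermediate (not isolated)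
15 | methyl (3R,4R,5R,6Z,10Z)-3,5-dihydroxy-11-iodo-7-methyl-4-(propan-2-yl)dodeca-6,10-dienoate | I/C(C)=C\CC/C(C)=C\[C@@H](O)[C@H](C(C)C)[C@H](O)CC(=O)OC | intermediate
16 | methyl 2-[(4R,5R,6R)-6-[(1Z,5Z)-6-iodo-2-methylhepta-1,5-dien-1-yl]-2,2-dimethyl-5-(propan-2-yl)-1,3-dioxan-4-yl]acetate | I/C(C)=C\CC/C(C)=C\[C@H]1OC(C)(C)O[C@H](CC(=O)OC)[C@H]1C(C)C | intermediate
17 | 2-[(4R,5R,6R)-6-[(1Z,5Z)-6-iodo-2-methylhepta-1,5-dien-1-yl]-2,2-dimethyl-5-(propan-2-yl)-1,3-dioxan-4-yl]acetic acid | I/C(C)=C\CC/C(C)=C\[C@H]1OC(C)(C)O[C@H](CC(=O)O)[C@H]1C(C)C | intermediate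
18 | 1,3-dioxo-1,3-dihydro-2H-isoindol-2-yl 2-[(4R,5R,6R)-6-[(1Z,5Z)-6-iodo-2-methylhepta-1,5-dien-1-yl]-2,2-dimethyl-5-(propan-2-yl)-1,3-dioxan-4-yl]acetate (key-step precursor) | I/C(C)=C\CC/C(C)=C\[C@H]1OC(C)(C)O[C@H](CC(=O)ON2C(=O)c3ccccc3C2=O)[C@H]1C(C)C | intermediate
19 | (1R,2Z,6Z,9R,13R)-3,7,11,11-tetramethyl-13-(propan-2-yl)-10,12-dioxabicyclo[7.3.1]trideca-2,6-diene (key-step product) | C/C1=C/[C@H]2OC(C)(C)O[C@@H]([C@H]2C(C)C)C/C(C)=C\CC1 | intermediate
20 | (1R,2R,3R,4Z,8Z)-5,9-dimethyl-2-(propan-2-yl)cyclodeca-4,8-diene-1,3-diol | C/C1=C/[C@@H](O)[C@H](C(C)C)[C@H](O)C/C(C)=C\CC1 | intermediate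
21 | (2Z,6Z,9R,10R)-9-hydroxy-3,7-dimethyl-10-(propan-2-yl)cyclodeca-2,6-dien-1-one | C/C1=C/C(=O)[C@H](C(C)C)[C@H](O)C/C(C)=C\CC1 | intermediate
22 | 4-[(tert-butyldimethylsilyl)oxy]benzaldehyde | O=Cc1ccc(O[Si](C)(C)C(C)(C)C)cc1 | starting material
23 | hemiacetal of 22 at the C9 hydroxyl of 21 (ring O8), held on trivalent samarium in the flask, drawn as the free hemiacetal | C/C1=C/C(=O)[C@H](C(C)C)[C@H](OC(O)c2ccc(O[Si](C)(C)C(C)(C)C)cc2)C/C(C)=C\CC1 | intermediate (not isolated)
24 | (1R,3Z,7Z,9R,10S)-9-hydroxy-3,7-dimethyl-10-(propan-2-yl)cyclodeca-3,7-dien-1-yl 4-[(tert-butyldimethylsilyl)oxy]benzoate | C/C1=C/[C@@H](O)[C@H](C(C)C)[C@H](OC(=O)c2ccc(O[Si](C)(C)C(C)(C)C)cc2)C/C(C)=C\CC1 | intermediate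
25 | (1R,3Z,7Z,9R,10S)-9-hydroxy-3,7-dimethyl-10-(propan-2-yl)cyclodeca-3,7-dien-1-yl 4-hydroxybenzoate | C/C1=C/[C@@H](O)[C@H](C(C)C)[C@H](OC(=O)c2ccc(O)cc2)C/C(C)=C\CC1 | target

**Step count and risk**

Total steps: 17. Longest linear sequence: 16 steps (steps 1–5 and 7–17, from neryl acetate); step 6 is the only side branch.

Steps most likely to fail:

1. Step 13 (proposed new method). The C9 radical may be reduced or abstract hydrogen before it meets nickel, two molecules may couple instead of one closing, or strain in the forming ten-membered ring may slow reductive elimination. The fallback uses known chemistry, ring-closing metathesis at C10=C1; it sets out from 3 and comes back at 19. Wittig methylenation of 3 (Ph3P=CH2, THF) gives (2Z)-3-methylhepta-2,6-dien-1-yl acetate F1. Methanolysis (K2CO3, MeOH) gives (2Z)-3-methylhepta-2,6-dien-1-ol F2, and Dess–Martin oxidation gives (2Z)-3-methylhepta-2,6-dienal F3. The titanium aldol of 9 with F3 under the conditions of step 7 gives syn aldol adduct F4. Transamidation (MeNHOMe·HCl, imidazole, CH2Cl2) gives Weinreb amide F5, and 2-methylallylmagnesium chloride (THF, −78 °C) gives 2-methylallyl ketone F6. Evans–Saksena reduction (Me4NBH(OAc)3, MeCN/AcOH) gives anti diol F7, and 2,2-dimethoxypropane/PPTS gives acetonide triene F8. Second-generation Grubbs catalyst in dilute CH2Cl2 at 40 °C should join the monosubstituted C1 alkene to the 1,1-disubstituted C10 alkene with loss of ethylene; the ring-cis (Z) alkene is the one a ten-membered ring favours, which gives 19.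

2. Step 16 (with the enone from step 15). Oxidation of the hindered ring allylic alcohol may be slow, hydroxy enone 21 may undergo transannular oxa-Michael addition or epimerise at C7, or the ring may hold the hemiacetal hydride away from C6. The fallback is direct acylation; it sets out from 20 and comes back at 24. 4-Hydroxybenzoic acid is silylated (TBSCl, imidazole, DMF) and the silyl ester is cleaved (K2CO3, MeOH/H2O) to give 4-[(tert-butyldimethylsilyl)oxy]benzoic acid F9. Steglich esterification of 20 with one equivalent of F9 (EDC·HCl, DMAP, CH2Cl2, 0 °C) should acylate the non-allylic O8, since an acyl group prefers the oxygen of the less acidic hydroxyl. That regioselectivity is not secured by mechanism; any O6 ester would be separated and equilibrated by acyl migration. The product is 24, and step 17 follows.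

3. Step 3. The α-iodo ylide may decompose in part, Z selectivity may erode, and excess base may attack the acetate. The fallback sets out from 3 and comes back at 4. Corey–Fuchs olefination (CBr4, PPh3, CH2Cl2, 0 °C) gives (2Z)-7,7-dibromo-3-methylhepta-2,6-dien-1-yl acetate F10. Palladium-catalysed Negishi methylation (MeZnCl, PdCl2(DPEphos), THF), selective for the bromide trans to the chain, gives (2Z,6Z)-7-bromo-3-methylocta-2,6-dien-1-yl acetate F11. Copper-catalysed halide exchange (CuI, NaI, trans-N,N′-dimethylcyclohexane-1,2-diamine, dioxane, 110 °C) proceeds with retention and gives 4.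

**Further compounds**

F1 | step 13 | (2Z)-3-methylhepta-2,6-dien-1-yl acetate | C=CCC/C(C)=C\COC(C)=O
F2 | step 13 | (2Z)-3-methylhepta-2,6-dien-1-ol | C=CCC/C(C)=C\CO
F3 | step 13 | (2Z)-3-methylhepta-2,6-dienal | C=CCC/C(C)=C\C=O
F4 | step 13 | (4S)-4-benzyl-3-[(2S,3R,4Z)-3-hydroxy-5-methyl-2-(propan-2-yl)nona-4,8-dienoyl]-1,3-thiazolidine-2-thione | C=CCC/C(C)=C\[C@@H](O)[C@H](C(C)C)C(=O)N1[C@@H](Cc2ccccc2)CSC1=S
F5 | step 13 | (2S,3R,4Z)-3-hydroxy-N-methoxy-N,5-dimethyl-2-(propan-2-yl)nona-4,8-dienamide | C=CCC/C(C)=C\[C@@H](O)[C@H](C(C)C)C(=O)N(C)OC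
F6 | step 13 | (5S,6R,7Z)-6-hydroxy-2,8-dimethyl-5-(propan-2-yl)dodeca-1,7,11-trien-4-one | C=CCC/C(C)=C\[C@@H](O)[C@H](C(C)C)C(=O)CC(C)=C
F7 | step 13 | (4R,5R,6R,7Z)-2,8-dimethyl-5-(propan-2-yl)dodeca-1,7,11-triene-4,6-diol | C=CCC/C(C)=C\[C@@H](O)[C@H](C(C)C)[C@H](O)CC(C)=C
F8 | step 13 | (4R,5R,6R)-2,2-dimethyl-6-[(1Z)-2-methylhexa-1,5-dien-1-yl]-4-(2-methylprop-2-en-1-yl)-5-(propan-2-yl)-1,3-dioxane | C=CCC/C(C)=C\[C@H]1OC(C)(C)O[C@H](CC(C)=C)[C@H]1C(C)C
F9 | step 16 | 4-[(tert-butyldimethylsilyl)oxy]benzoic acid | O=C(O)c1ccc(O[Si](C)(C)C(C)(C)C)cc1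
F10 | step 3 | (2Z)-7,7-dibromo-3-methylhepta-2,6-dien-1-yl acetate | BrC(Br)=CCC/C(C)=C\COC(C)=O
F11 | step 3 | (2Z,6Z)-7-bromo-3-methylocta-2,6-dien-1-yl acetate | Br/C(C)=C\CC/C(C)=C\COC(C)=O
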